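**Retrosynthetic overview**

1. Target 17 comes from chromone 16 (5-OMe, 7-O-isopropyl) by one BCl3 treatment. Chelation between the C4 carbonyl and O5 removes the peri methyl group, the secondary isopropyl group at O7 is cleaved as well, and the methyl ethers at C6, C8, C2' and C3' stay.
2. Ring C of 16 is cut at O1–C2 and C3–C4. The feature used is that in the pyranone ring C2 carries both O1 and ring B, while C3 is bound to the C4 carbonyl. This is the polarity of a terminal aryl alkyne (aryl-bearing carbon becomes C2, CH terminus becomes C3) meeting an aroylium carbon (C4) whose ring A holds an ortho ether oxygen (O1).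
3. The fragments are aroyl chloride 9 (ring A, mirror plane through C1 and C4, both ortho positions methoxy, para position isopropoxy) and alkyne 12 (ring B). The ortho oxygens are carried as methyl ethers, so whichever closes ring C, the one left at C5 is the peri methyl ether that BCl3 singles out; only O7 needs a separate isopropyl group.
4. 9 comes from acid 8, from penta-alkoxybenzene 6 (lithiation, CO2), from phenol 4 (O-isopropylation), from 1,2,4,5-tetramethoxybenzene 1 (lithiation, borylation, oxidation). 12 comes from 2,3-dimethoxybenzaldehyde 10 by one-carbon homologation.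
5. Ring order: rings A and B are bought as benzene rings; ring C is the only ring formed, in step 6.

Key step: step 6

Assumption: 1,2,4,5-tetramethoxybenzene, 2-bromopropane, 2,3-dimethoxybenzaldehyde and all reagents named (including dimethyl (1-diazo-2-oxopropyl)phosphonate) are bought.

**Route**

Step 1
Reactants: 1 1,2,4,5-tetramethoxybenzene
Product: 4 2,3,5,6-tetramethoxyphenol, via aryllithium 2 (not isolated), via dimethyl arylboronate 3 (not isolated)
Conditions: n-BuLi (1.05 equiv), TMEDA, THF, 0 °C to rt; B(OMe)3, −78 °C to rt; AcOH, 30% aq. H2O2, 0 °C; under N2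
Reagents that add atoms: hydrogen peroxide, OO
Why: Directed ortho-metalation, borylation and oxidation: n-BuLi removes one of the two equivalent ring hydrogens of 1, each flanked by two methoxy groups, aryllithium 2 is trapped by B(OMe)3 as boronate 3, and hydroperoxide induces the 1,2-aryl shift from boron to oxygen that should give phenol 4 after hydrolysis.

Step 2
Reactants: 4 2,3,5,6-tetramethoxyphenol; 5 2-bromopropane
Product: 6 1,2,4,5-tetramethoxy-3-(propan-2-yloxy)benzene
Conditions: K2CO3, DMF, 60 °C, under N2; 5 (1.5 equiv)
Reagents that add atoms: none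
Why: Williamson ether synthesis: the single phenoxide of 4 is alkylated on oxygen by the secondary bromide in DMF, the small excess of bromide making up for loss to propene, and exclusion of air protects the electron-rich phenol.

Step 3
Reactants: 6 1,2,4,5-tetramethoxy-3-(propan-2-yloxy)benzene
Product: 8 2,3,5,6-tetramethoxy-4-(propan-2-yloxy)benzoic acid, via aryllithium 7 (not isolated)
Conditions: n-BuLi, TMEDA, THF, −20 to 0 °C; CO2, −78 °C to rt; cold dilute aq. HCl
Reagents that add atoms: carbon dioxide, O=C=O
Why: Directed ortho-metalation followed by carboxylation: the only ring hydrogen of 6 lies between two methoxy groups that acidify it and bind lithium, and aryllithium 7 adds to CO2.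

Step 4
Reactants: 8 2,3,5,6-tetramethoxy-4-(propan-2-yloxy)benzoic acid
Product: 9 2,3,5,6-tetramethoxy-4-(propan-2-yloxy)benzoyl chloride
Conditions: (COCl)2, cat. DMF, CH2Cl2, 0 °C to rt; volatiles removed, used crude
Reagents that add atoms: oxalyl chloride, O=C(Cl)C(=O)Cl
Why: Acid chloride formation with oxalyl chloride under DMF catalysis (Vilsmeier-type chloroiminium activation) runs cold and without water, so the electron-rich acid should be converted before protodecarboxylation or ether loss can set in.

Step 5
Reactants: 10 2,3-dimethoxybenzaldehyde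
Product: 12 1-ethynyl-2,3-dimethoxybenzene, via diazoalkene 11 (not isolated)
Conditions: dimethyl (1-diazo-2-oxopropyl)phosphonate, K2CO3, MeOH, 0 °C to rt
Reagents that add atoms: dimethyl (1-diazo-2-oxopropyl)phosphonate, CC(=O)C(=[N+]=[N-])P(=O)(OC)OC
Why: Seyferth–Gilbert homologation in the Ohira–Bestmann variant: the diazomethylphosphonate anion released by methanolysis olefinates the aldehyde to diazoalkene 11, which loses N2 and rearranges by 1,2-hydrogen shift to the terminal alkyne; the aldehyde has no α-hydrogen and the methyl ethers are inert.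

Step 6
Reactants: 9 2,3,5,6-tetramethoxy-4-(propan-2-yloxy)benzoyl chloride; 12 1-ethynyl-2,3-dimethoxybenzene
Product: 16 2-(2,3-dimethoxyphenyl)-5,6,8-trimethoxy-7-(propan-2-yloxy)chromen-4-one, via aroylium ion 13 (not isolated), via vinyl cation 14 (not isolated), via oxonium ion 15 (not isolated)
Conditions: SnCl4 (1.2 equiv), CH2Cl2, −20 °C to rt; 12 (1.3 equiv) added slowly to 9/SnCl4
Reagents that add atoms: none
Why: SnCl4 ionises 9 to aroylium ion 13, which adds in a Friedel–Crafts acylation to the CH terminus of 12 (Markovnikov sense) and so forms C3–C4 and vinyl cation 14, whose charge sits on the carbon bearing ring B and is stabilised by that ring. An ortho methoxy oxygen of ring A then attacks the digonal cationic carbon in a 6-endo-dig closure that forms O1–C2 and ring C as the O-methyl oxonium ion 15, and chloride from SnCl5− takes the methyl group by SN2 as chloromethane, which returns SnCl4 and the neutral chromone 16. The closest known reaction type is the domino Friedel–Crafts acylation of alkynes with 2-methoxybenzoyl chlorides followed by demethylative annulation to chromones. No stereocentre is formed. The step needs regioselectivity for aryl at C2, which the terminal alkyne secures because only attack at its CH end gives an aryl-stabilised cation, and chemoselectivity for the alkyne over ring B, which should hold because the π bond conjugated to the dimethoxyphenyl ring is the most nucleophilic site. The two ortho methoxy groups of 9 are related by the mirror plane through C1 and C4 of ring A, so closure through either gives the same chromone, and the isopropyl ether at the para position is not held near the tin-bound carbonyl and should survive SnCl4 at these temperatures.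

Step 7
Reactants: 16 2-(2,3-dimethoxyphenyl)-5,6,8-trimethoxy-7-(propan-2-yloxy)chromen-4-one
Product: 17 5,7-dihydroxy-2-(2,3-dimethoxyphenyl)-6,8-dimethoxychromen-4-one (5,7-dihydroxy-6,8,2',3'-tetramethoxyflavone)
Conditions: BCl3 (5 equiv, 1 M in CH2Cl2), CH2Cl2, −78 °C to rt; 1 M aq. HCl work-up
Reagents that add atoms: none
Why: Lewis-acid ether cleavage: BCl3 bound between the C4 carbonyl and O5 should remove the peri methyl group as chloromethane and the secondary isopropyl group at O7 as 2-chloropropane, while the non-chelated primary methyl ethers at C6, C8, C2' and C3' react far more slowly at these temperatures.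

**Compound list**

1 | 1,2,4,5-tetramethoxybenzene | COc1cc(OC)c(OC)cc1OC | starting material
2 | (2,3,5,6-tetramethoxyphenyl)lithium (aryllithium) | [Li]c1c(OC)c(OC)cc(OC)c1OC | intermediate
3 | dimethyl (2,3,5,6-tetramethoxyphenyl)boronate (dimethyl arylboronate) | COB(OC)c1c(OC)c(OC)cc(OC)c1OC | intermediate
4 | 2,3,5,6-tetramethoxyphenol | COc1cc(OC)c(OC)c(O)c1OC | intermediate
5 | 2-bromopropane | CC(C)Br | starting material
6 | 1,2,4,5-tetramethoxy-3-(propan-2-yloxy)benzene | COc1cc(OC)c(OC)c(OC(C)C)c1OC | intermediate
7 | [2,3,5,6-tetramethoxy-4-(propan-2-yloxy)phenyl]lithium (aryllithium) | [Li]c1c(OC)c(OC)c(OC(C)C)c(OC)c1OC | intermediate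
8 | 2,3,5,6-tetramethoxy-4-(propan-2-yloxy)benzoic acid | COc1c(OC)c(C(=O)O)c(OC)c(OC)c1OC(C)C | intermediate
9 | 2,3,5,6-tetramethoxy-4-(propan-2-yloxy)benzoyl chloride | COc1c(OC)c(C(=O)Cl)c(OC)c(OC)c1OC(C)C | intermediate
10 | 2,3-dimethoxybenzaldehyde | COc1cccc(C=O)c1OC | starting material
11 | 1-(2-diazoethenyl)-2,3-dimethoxybenzene (diazoalkene) | COc1cccc(C=C=[N+]=[N-])c1OC | intermediate
12 | 1-ethynyl-2,3-dimethoxybenzene | C#Cc1cccc(OC)c1OC | intermediate
13 | 2,3,5,6-tetramethoxy-4-(propan-2-yloxy)benzoylium (aroylium ion) | COc1c(OC)c(C#[O+])c(OC)c(OC)c1OC(C)C | intermediate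
14 | 1-(2,3-dimethoxyphenyl)-3-oxo-3-[2,3,5,6-tetramethoxy-4-(propan-2-yloxy)phenyl]prop-1-en-1-ylium (vinyl cation) | COc1cccc([C+]=CC(=O)c2c(OC)c(OC)c(OC(C)C)c(OC)c2OC)c1OC | intermediate
15 | 2-(2,3-dimethoxyphenyl)-5,6,8-trimethoxy-1-methyl-4-oxo-7-(propan-2-yloxy)-4H-chromen-1-ium (oxonium ion) | COc1cccc(C2=CC(=O)c3c(OC)c(OC)c(OC(C)C)c(OC)c3[O+]2C)c1OC | intermediate
16 | 2-(2,3-dimethoxyphenyl)-5,6,8-trimethoxy-7-(propan-2-yloxy)chromen-4-one | COc1cccc(-c2cc(=O)c3c(OC)c(OC)c(OC(C)C)c(OC)c3o2)c1OC | intermediate
17 | 5,7-dihydroxy-2-(2,3-dimethoxyphenyl)-6,8-dimethoxychromen-4-one (5,7-dihydroxy-6,8,2',3'-tetramethoxyflavone) | COc1cccc(-c2cc(=O)c3c(O)c(OC)c(O)c(OC)c3o2)c1OC | target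

**Step count**

Total steps: 7. Longest linear sequence: 6 (steps 1, 2, 3, 4, 6, 7); step 5 is the one-step side branch to alkyne 12.

**Steps most likely to fail**

Step 6. The aryl-stabilised vinyl cation may be intercepted by chloride, or the electron-rich alkyne may oligomerise under SnCl4, before the ether oxygen closes ring C. Fallback: the C–C bond is made without a free cation and the ring is closed in separate operations. Setting out from 9 and 12, an acyl Sonogashira coupling (PdCl2(PPh3)2, copper iodide CuI, Et3N, THF, rt) would give the ynone 3-(2,3-dimethoxyphenyl)-1-[2,3,5,6-tetramethoxy-4-(propan-2-yloxy)phenyl]prop-2-yn-1-one F1. BCl3 (CH2Cl2, −78 to 0 °C) would then cleave the isopropyl ether and, under chelation to the ketone, one ortho methyl ether to give 1-(2,4-dihydroxy-3,5,6-trimethoxyphenyl)-3-(2,3-dimethoxyphenyl)prop-2-yn-1-one F2. TfOH-promoted 6-endo-dig oxa-Michael cyclisation of this o-alkynoylphenol would give 2-(2,3-dimethoxyphenyl)-7-hydroxy-5,6,8-trimethoxychromen-4-one F3. Chelation-controlled cleavage of its 5-methyl ether with BCl3 comes back to the route at the target 17.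

Step 7. Once O5 is bound to boron, a neighbouring methyl ether may be cleaved as well (over-dealkylation), or one of the two intended cleavages may stall. Fallback: the two cleavages are taken apart, and the methyl ether is removed by a nucleophilic, chelation-directed reagent instead of a strong Lewis acid, so that no reagent has to choose among all six ethers at once. Setting out from 16, MgI2·OEt2 (toluene, 80 °C) would remove only the peri methyl group, by iodide attack on the ether held in a magnesium chelate with the C4 carbonyl, to give 2-(2,3-dimethoxyphenyl)-5-hydroxy-6,8-dimethoxy-7-(propan-2-yloxy)chromen-4-one F4. Cleavage of the remaining isopropyl ether alone (BCl3, 1.5 equiv, CH2Cl2, −78 °C) comes back to the route at the target 17.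

Step 1. The phenol, once released in the presence of peroxide, may be oxidised further towards a quinone, or the di-ortho-methoxy boronate may be protodeboronated before it is oxidised. Fallback: the oxygen is introduced by formylation and Baeyer–Villiger rearrangement, which keeps the new oxygen masked as an ester while oxidant is present. Setting out from 1, lithiation as in step 1 followed by DMF would give 2,3,5,6-tetramethoxybenzaldehyde F5. Baeyer–Villiger oxidation with mCPBA (CH2Cl2, 0 °C) would give 2,3,5,6-tetramethoxyphenyl formate F6. Methanolysis of the formate (K2CO3, MeOH, under N2) comes back to the route at phenol 4.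

**Further compounds**

F1 | step 6 | 3-(2,3-dimethoxyphenyl)-1-[2,3,5,6-tetramethoxy-4-(propan-2-yloxy)phenyl]prop-2-yn-1-one | COc1cccc(C#CC(=O)c2c(OC)c(OC)c(OC(C)C)c(OC)c2OC)c1OC
F2 | step 6 | 1-(2,4-dihydroxy-3,5,6-trimethoxyphenyl)-3-(2,3-dimethoxyphenyl)prop-2-yn-1-one | COc1cccc(C#CC(=O)c2c(O)c(OC)c(O)c(OC)c2OC)c1OC
F3 | step 6 | 2-(2,3-dimethoxyphenyl)-7-hydroxy-5,6,8-trimethoxychromen-4-one | COc1cccc(-c2cc(=O)c3c(OC)c(OC)c(O)c(OC)c3o2)c1OC
F4 | step 7 | 2-(2,3-dimethoxyphenyl)-5-hydroxy-6,8-dimethoxy-7-(propan-2-yloxy)chromen-4-one | COc1cccc(-c2cc(=O)c3c(O)c(OC)c(OC(C)C)c(OC)c3o2)c1OC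
F5 | step 1 | 2,3,5,6-tetramethoxybenzaldehyde | COc1cc(OC)c(OC)c(C=O)c1OC
F6 | step 1 | 2,3,5,6-tetramethoxyphenyl formate | COc1cc(OC)c(OC)c(OC=O)c1OC
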